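**Retrosynthetic overview**

1. The route rests on ring C of the flavone unit: C4'' is a carbonyl carbon lying between C4a'' and C3'', and the ring oxygen O1'' is bound to C8a'', the neighbour of the biaryl carbon C8''. Cutting C4a''–C4'', C4''–C3'' and O1''–C2'' leads back to an ortho-iodophenol (iodine on C4a'', hydroxyl on C8a'', aryl on C8''), CO and a 4-benzyloxyphenyl alkyne.
2. The iodophenol is a tetra-ortho-oxygenated biaryl. Its C6–C8'' bond is made before any heterocycle, by Negishi coupling of two symmetric pieces that both come from 3,5-bis(benzyloxy)phenol: a 2,6-dibenzyloxy-4-silyloxyphenylzinc and a 2,6-diiodophenyl acetate with two equivalent iodides.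
3. Ring C of the flavone unit is closed second (carbonylative annulation) and ring C of the flavanone unit last. The silyl-marked oxygen is freed, an acetyl group is placed ortho to it, and a tert-butyl beta-keto ester / Knoevenagel / cinchona-thiourea oxa-Michael sequence sets C2 (S); decarboxylation and hydrogenolysis finish the route.

Key step: step 6

Locants: unprimed = flavanone unit, double-primed = flavone unit.

Remark 1: the target SMILES fixes only C2 (S) and not the hindered C6–C8'' axis, so the axis is left uncontrolled; from compound 15 on, each compound may be a mixture of slowly interconverting atropisomers.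

Remark 2: the quinidine-derived thiourea is assumed to give the 2S series; the sense of induction has to be confirmed on a model, and the quinine-derived pseudoenantiomer takes its place if it proves opposite.

**Route**

Step 1
Reactants: 1 3,5-bis(benzyloxy)phenol
Product: 2 [3,5-bis(benzyloxy)phenoxy]triisopropylsilane
Conditions: i-Pr3SiCl, imidazole, DMF, rt
Reagents that add atoms: chlorotriisopropylsilane, CC(C)[Si](Cl)(C(C)C)C(C)C
Why: Imidazole-promoted O-silylation of a phenol; the bulky, weakly coordinating silyl ether marks the one oxygen that later becomes O1 of the flavanone unit and does not direct metalation.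

Step 2
Reactants: 1 3,5-bis(benzyloxy)phenol
Product: 3 3,5-bis(benzyloxy)phenyl acetate
Conditions: Ac2O, pyridine, DMAP (cat.), CH2Cl2, 0 °C to rt
Reagents that add atoms: acetic anhydride, CC(=O)OC(C)=O
Why: O-acetylation turns the strongly donating hydroxyl into a weakly donating acetoxy group, so that the two benzyloxy groups alone steer the following electrophilic substitution.

Step 3
Reactants: 3 3,5-bis(benzyloxy)phenyl acetate
Product: 4 3,5-bis(benzyloxy)-2,6-diiodophenyl acetate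
Conditions: NIS (2.3 equiv), CF3CO2H (0.3 equiv), MeCN, 0 °C to rt, dark
Reagents that add atoms: N-iodosuccinimide, O=C1CCC(=O)N1I
Why: Electrophilic aromatic iodination; as in other 5-substituted resorcinol diethers, attack should go to the two equivalent carbons para to one benzyloxy group and ortho to the other (C2 and C6, next to the acetoxy group) and not to C4 between the two ethers, giving the symmetric 2,6-diiodide.

Step 4
Reactants: 2 [3,5-bis(benzyloxy)phenoxy]triisopropylsilane; 4 3,5-bis(benzyloxy)-2,6-diiodophenyl acetate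
Product: 7 3,5-bis(benzyloxy)-2-[2,6-bis(benzyloxy)-4-(triisopropylsilyloxy)phenyl]-6-iodophenyl acetate, via aryllithium 5 (not isolated), via arylzinc chloride 6 (not isolated)
Conditions: n-BuLi (1.0 equiv), THF, 0 °C; ZnCl2 (1.1 equiv), 0 °C to rt; then added slowly to 4 (3 equiv), Pd2(dba)3 (2 mol%), RuPhos (8 mol%), THF, 60 °C; excess 4 recovered
Reagents that add atoms: none
Why: Directed ortho-lithiation at the carbon flanked by two benzyloxy groups, transmetalation to zinc and Negishi coupling with a dialkylbiarylphosphine ligand (established for tetra-ortho-substituted biaryls); the two iodides of 4 are equivalent, so one coupling, favoured by the excess of 4, gives a single regioisomer and keeps the iodide needed in step 6.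

Step 5
Reactants: 7 3,5-bis(benzyloxy)-2-[2,6-bis(benzyloxy)-4-(triisopropylsilyloxy)phenyl]-6-iodophenyl acetate
Product: 8 2-[2,6-bis(benzyloxy)-4-(triisopropylsilyloxy)phenyl]-3,5-bis(benzyloxy)-6-iodophenol
Conditions: pyrrolidine (3 equiv), THF, 0 °C to rt
Reagents that add atoms: none
Why: Aminolysis of an aryl acetate by a secondary amine, which should leave the aryl silyl ether, the benzyl ethers and the aryl iodide untouched.

Step 6
Reactants: 8 2-[2,6-bis(benzyloxy)-4-(triisopropylsilyloxy)phenyl]-3,5-bis(benzyloxy)-6-iodophenol; 9 1-(benzyloxy)-4-ethynylbenzene; 10 carbon monoxide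
Product: 13 5,7-bis(benzyloxy)-2-[4-(benzyloxy)phenyl]-8-[2,6-bis(benzyloxy)-4-(triisopropylsilyloxy)phenyl]chromen-4-one, via hydroxyaryl ynone 11 (not isolated), via enaminone 12 (not isolated)
Conditions: PdCl2(PPh3)2 (5 mol%), 9 (1.5 equiv), CO (20 bar), Et2NH (solvent), 120 °C, autoclave
Reagents that add atoms: none
Why: Zerovalent palladium, formed in situ from PdCl2(PPh3)2, inserts into the C–I bond at the future C4a'', CO insertion gives an aroyl complex of divalent palladium, and coupling with the amine-activated alkyne 9 gives the 2-hydroxyaryl ynone 11; the closest known reaction is the carbonylative annulation of ortho-iodophenols with aryl acetylenes in a secondary amine. Et2NH then adds to the ynone to give enaminone 12, and the phenolic oxygen displaces the amine by conjugate addition–elimination, so ring C of the flavone unit closes in the 6-endo mode (O1''–C2'') and the 5-exo path to an aurone is avoided. Three bonds (C4a''–C4'', C4''–C3'', O1''–C2'') and one ring are formed, and no stereocentre. The regiochemistry is fixed by the substrate: the only hydroxyl of 8 lies between the iodinated carbon and the biaryl carbon, so the aryl group must end up on C8''. The step needs carbonylative over direct coupling (which would lead to a 2-arylbenzofuran) and alkyne capture over aminocarbonylation by Et2NH; the CO pressure, the excess of 9 and the two ortho substituents on the aryl–palladium complex should all favour CO insertion and alkyne capture. The silyl ether, the benzyl ethers and the hindered biaryl should be inert under these conditions.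

Step 7
Reactants: 13 5,7-bis(benzyloxy)-2-[4-(benzyloxy)phenyl]-8-[2,6-bis(benzyloxy)-4-(triisopropylsilyloxy)phenyl]chromen-4-one
Product: 14 5,7-bis(benzyloxy)-2-[4-(benzyloxy)phenyl]-8-[2,6-bis(benzyloxy)-4-hydroxyphenyl]chromen-4-one
Conditions: Bu4NF (1.1 equiv), AcOH (1.1 equiv), THF, 0 °C
Reagents that add atoms: none
Why: Fluoride cleavage of the aryl silyl ether, buffered with AcOH so that no free phenoxide or hydroxide touches the flavone, frees the one differentiated oxygen.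

Step 8
Reactants: 14 5,7-bis(benzyloxy)-2-[4-(benzyloxy)phenyl]-8-[2,6-bis(benzyloxy)-4-hydroxyphenyl]chromen-4-one
Product: 15 5,7-bis(benzyloxy)-2-[4-(benzyloxy)phenyl]-8-[2,6-bis(benzyloxy)-4-hydroxy-3-iodophenyl]chromen-4-one
Conditions: NIS (1.0 equiv), CH2Cl2, −40 °C to 0 °C
Reagents that add atoms: N-iodosuccinimide, O=C1CCC(=O)N1I
Why: Electrophilic iodination ortho to the only free phenol; the two open carbons of that ring are equivalent and the most electron-rich sites of the molecule, the first iodine should slow a second substitution, and the biaryl axis becomes a stereogenic element from here on.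

Step 9
Reactants: 15 5,7-bis(benzyloxy)-2-[4-(benzyloxy)phenyl]-8-[2,6-bis(benzyloxy)-4-hydroxy-3-iodophenyl]chromen-4-one
Product: 17 8-[3-acetyl-2,6-bis(benzyloxy)-4-hydroxyphenyl]-5,7-bis(benzyloxy)-2-[4-(benzyloxy)phenyl]chromen-4-one, via enol ether 16 (not isolated)
Conditions: tributyl(1-ethoxyvinyl)stannane (2 equiv), PdCl2(PPh3)2 (5 mol%), toluene, 100 °C; then 1 M HCl, THF, rt
Reagents that add atoms: tributyl(1-ethoxyvinyl)stannane, CCCC[Sn](CCCC)(CCCC)C(=C)OCC; water, O
Why: Stille coupling with the 1-ethoxyvinylstannane as an acetyl anion equivalent, then acid hydrolysis of the enol ether, gives the 2-hydroxyaryl methyl ketone without a Lewis acid, so the benzyl ethers that a Fries rearrangement would endanger are spared.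

Step 10
Reactants: 17 8-[3-acetyl-2,6-bis(benzyloxy)-4-hydroxyphenyl]-5,7-bis(benzyloxy)-2-[4-(benzyloxy)phenyl]chromen-4-one
Product: 18 tert-butyl 3-{2,4-bis(benzyloxy)-3-[5,7-bis(benzyloxy)-2-(4-benzyloxyphenyl)-4-oxochromen-8-yl]-6-hydroxyphenyl}-3-oxopropanoate
Conditions: LiN(SiMe3)2 (3.3 equiv), THF, −78 °C; Boc2O (1.2 equiv), −78 to −20 °C; AcOH quench
Reagents that add atoms: di-tert-butyl dicarbonate, CC(C)(C)OC(=O)OC(=O)OC(C)(C)C
Why: Claisen-type C-acylation of the lithium enolate (phenoxide–enolate dianion) with Boc2O, the third equivalent of base holding the more acidic beta-keto ester as its enolate; the flavone and the benzyl ethers offer no competing acidic site at −78 °C.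

Step 11
Reactants: 18 tert-butyl 3-{2,4-bis(benzyloxy)-3-[5,7-bis(benzyloxy)-2-(4-benzyloxyphenyl)-4-oxochromen-8-yl]-6-hydroxyphenyl}-3-oxopropanoate; 19 4-(benzyloxy)benzaldehyde
Product: 20 tert-butyl 2-{2,4-bis(benzyloxy)-3-[5,7-bis(benzyloxy)-2-(4-benzyloxyphenyl)-4-oxochromen-8-yl]-6-hydroxybenzoyl}-3-[4-(benzyloxy)phenyl]prop-2-enoate (E/Z mixture)
Conditions: 19 (1.2 equiv), piperidine (0.2 equiv), AcOH (0.2 equiv), 4 Å MS, toluene, rt
Reagents that add atoms: none
Why: Knoevenagel condensation of the beta-keto ester with a non-enolisable aryl aldehyde under piperidinium acetate catalysis with removal of water; the hydrogen-bonded phenol stays free for the ring closure.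

Step 12
Reactants: 20 tert-butyl 2-{2,4-bis(benzyloxy)-3-[5,7-bis(benzyloxy)-2-(4-benzyloxyphenyl)-4-oxochromen-8-yl]-6-hydroxybenzoyl}-3-[4-(benzyloxy)phenyl]prop-2-enoate
Product: 22 (2S)-5,7-bis(benzyloxy)-2-[4-(benzyloxy)phenyl]-6-[5,7-bis(benzyloxy)-2-(4-benzyloxyphenyl)-4-oxochromen-8-yl]chroman-4-one, via flavanone 3-carboxylate 21 (not isolated)
Conditions: 3,5-bis(trifluoromethyl)phenyl thiourea of 9-amino-9-deoxy-epi-quinidine (10 mol%), toluene, −25 °C; then TsOH·H2O (0.5 equiv), 80 °C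
Reagents that add atoms: none
Why: Bifunctional thiourea–tertiary amine catalysis of the intramolecular 6-endo-trig oxa-Michael addition (known for alkylidene beta-keto esters of 2-hydroxyaryl ketones): the thiourea binds the beta-keto ester and the quinuclidine nitrogen delivers the phenol to one face of the alkylidene, which sets C2 as S; acid then cleaves the tert-butyl ester and the beta-keto acid loses CO2 without involving C2.

Step 13
Reactants: 22 (2S)-5,7-bis(benzyloxy)-2-[4-(benzyloxy)phenyl]-6-[5,7-bis(benzyloxy)-2-(4-benzyloxyphenyl)-4-oxochromen-8-yl]chroman-4-one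
Product: 23 (2S)-5,7-dihydroxy-2-(4-hydroxyphenyl)-6-[5,7-dihydroxy-2-(4-hydroxyphenyl)-4-oxochromen-8-yl]chroman-4-one
Conditions: H2 (1 atm), 10% Pd/C, THF/MeOH, rt
Reagents that add atoms: none
Why: Hydrogenolysis of the six aryl benzyl ethers under neutral conditions, which normally retain the flavone C2''=C3'' bond, both ketones and the benzylic C2–O1 bond of a flavanone, and which should not open the flavanone ring, so C2 keeps its configuration.

**Compound list**

1 | 3,5-bis(benzyloxy)phenol | Oc1cc(OCc2ccccc2)cc(OCc2ccccc2)c1 | starting material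
2 | [3,5-bis(benzyloxy)phenoxy]triisopropylsilane | CC(C)[Si](Oc1cc(OCc2ccccc2)cc(OCc2ccccc2)c1)(C(C)C)C(C)C | intermediate
3 | 3,5-bis(benzyloxy)phenyl acetate | CC(=O)Oc1cc(OCc2ccccc2)cc(OCc2ccccc2)c1 | intermediate
4 | 3,5-bis(benzyloxy)-2,6-diiodophenyl acetate | CC(=O)Oc1c(I)c(OCc2ccccc2)cc(OCc2ccccc2)c1I | intermediate
5 | [2,6-bis(benzyloxy)-4-(triisopropylsilyloxy)phenyl]lithium | [Li]c1c(OCc2ccccc2)cc(O[Si](C(C)C)(C(C)C)C(C)C)cc1OCc1ccccc1 | intermediate (not isolated)
6 | [2,6-bis(benzyloxy)-4-(triisopropylsilyloxy)phenyl]zinc chloride | Cl[Zn]c1c(OCc2ccccc2)cc(O[Si](C(C)C)(C(C)C)C(C)C)cc1OCc1ccccc1 | intermediate (not isolated)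
7 | 3,5-bis(benzyloxy)-2-[2,6-bis(benzyloxy)-4-(triisopropylsilyloxy)phenyl]-6-iodophenyl acetate | CC(=O)Oc1c(I)c(OCc2ccccc2)cc(OCc2ccccc2)c1-c1c(OCc2ccccc2)cc(O[Si](C(C)C)(C(C)C)C(C)C)cc1OCc1ccccc1 | intermediate
8 | 2-[2,6-bis(benzyloxy)-4-(triisopropylsilyloxy)phenyl]-3,5-bis(benzyloxy)-6-iodophenol | Oc1c(I)c(OCc2ccccc2)cc(OCc2ccccc2)c1-c1c(OCc2ccccc2)cc(O[Si](C(C)C)(C(C)C)C(C)C)cc1OCc1ccccc1 | intermediate
9 | 1-(benzyloxy)-4-ethynylbenzene | C#Cc1ccc(OCc2ccccc2)cc1 | starting material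
10 | carbon monoxide | [C-]#[O+] | starting material
11 | 1-{4,6-bis(benzyloxy)-3-[2,6-bis(benzyloxy)-4-(triisopropylsilyloxy)phenyl]-2-hydroxyphenyl}-3-[4-(benzyloxy)phenyl]prop-2-yn-1-one | O=C(C#Cc1ccc(OCc2ccccc2)cc1)c1c(O)c(-c2c(OCc3ccccc3)cc(O[Si](C(C)C)(C(C)C)C(C)C)cc2OCc2ccccc2)c(OCc2ccccc2)cc1OCc1ccccc1 | intermediate (not isolated)
12 | 1-{4,6-bis(benzyloxy)-3-[2,6-bis(benzyloxy)-4-(triisopropylsilyloxy)phenyl]-2-hydroxyphenyl}-3-[4-(benzyloxy)phenyl]-3-(diethylamino)prop-2-en-1-one (double-bond geometry not defined) | CCN(CC)C(=CC(=O)c1c(O)c(-c2c(OCc3ccccc3)cc(O[Si](C(C)C)(C(C)C)C(C)C)cc2OCc2ccccc2)c(OCc2ccccc2)cc1OCc1ccccc1)c1ccc(OCc2ccccc2)cc1 | intermediate (not isolated)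
13 | 5,7-bis(benzyloxy)-2-[4-(benzyloxy)phenyl]-8-[2,6-bis(benzyloxy)-4-(triisopropylsilyloxy)phenyl]chromen-4-one | O=c1cc(-c2ccc(OCc3ccccc3)cc2)oc2c(-c3c(OCc4ccccc4)cc(O[Si](C(C)C)(C(C)C)C(C)C)cc3OCc3ccccc3)c(OCc3ccccc3)cc(OCc3ccccc3)c12 | intermediate
14 | 5,7-bis(benzyloxy)-2-[4-(benzyloxy)phenyl]-8-[2,6-bis(benzyloxy)-4-hydroxyphenyl]chromen-4-one | O=c1cc(-c2ccc(OCc3ccccc3)cc2)oc2c(-c3c(OCc4ccccc4)cc(O)cc3OCc3ccccc3)c(OCc3ccccc3)cc(OCc3ccccc3)c12 | intermediate
15 | 5,7-bis(benzyloxy)-2-[4-(benzyloxy)phenyl]-8-[2,6-bis(benzyloxy)-4-hydroxy-3-iodophenyl]chromen-4-one (axis not controlled) | O=c1cc(-c2ccc(OCc3ccccc3)cc2)oc2c(-c3c(OCc4ccccc4)c(I)c(O)cc3OCc3ccccc3)c(OCc3ccccc3)cc(OCc3ccccc3)c12 | intermediate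
16 | 8-[2,6-bis(benzyloxy)-3-(1-ethoxyvinyl)-4-hydroxyphenyl]-5,7-bis(benzyloxy)-2-[4-(benzyloxy)phenyl]chromen-4-one | CCOC(=C)c1c(O)cc(OCc2ccccc2)c(-c2c(OCc3ccccc3)cc(OCc3ccccc3)c3c(=O)cc(-c4ccc(OCc5ccccc5)cc4)oc23)c1OCc1ccccc1 | intermediate (not isolated)
17 | 8-[3-acetyl-2,6-bis(benzyloxy)-4-hydroxyphenyl]-5,7-bis(benzyloxy)-2-[4-(benzyloxy)phenyl]chromen-4-one | CC(=O)c1c(O)cc(OCc2ccccc2)c(-c2c(OCc3ccccc3)cc(OCc3ccccc3)c3c(=O)cc(-c4ccc(OCc5ccccc5)cc4)oc23)c1OCc1ccccc1 | intermediate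
18 | tert-butyl 3-{2,4-bis(benzyloxy)-3-[5,7-bis(benzyloxy)-2-(4-benzyloxyphenyl)-4-oxochromen-8-yl]-6-hydroxyphenyl}-3-oxopropanoate | CC(C)(C)OC(=O)CC(=O)c1c(O)cc(OCc2ccccc2)c(-c2c(OCc3ccccc3)cc(OCc3ccccc3)c3c(=O)cc(-c4ccc(OCc5ccccc5)cc4)oc23)c1OCc1ccccc1 | intermediate
19 | 4-(benzyloxy)benzaldehyde | O=Cc1ccc(OCc2ccccc2)cc1 | starting material
20 | tert-butyl 2-{2,4-bis(benzyloxy)-3-[5,7-bis(benzyloxy)-2-(4-benzyloxyphenyl)-4-oxochromen-8-yl]-6-hydroxybenzoyl}-3-[4-(benzyloxy)phenyl]prop-2-enoate (E/Z mixture) | CC(C)(C)OC(=O)C(=Cc1ccc(OCc2ccccc2)cc1)C(=O)c1c(O)cc(OCc2ccccc2)c(-c2c(OCc3ccccc3)cc(OCc3ccccc3)c3c(=O)cc(-c4ccc(OCc5ccccc5)cc4)oc23)c1OCc1ccccc1 | intermediate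
21 | tert-butyl (2S)-5,7-bis(benzyloxy)-2-[4-(benzyloxy)phenyl]-6-[5,7-bis(benzyloxy)-2-(4-benzyloxyphenyl)-4-oxochromen-8-yl]-4-oxochromane-3-carboxylate (C3 not defined) | O=C1C(C(=O)OC(C)(C)C)[C@@H](c2ccc(OCc3ccccc3)cc2)Oc2cc(OCc3ccccc3)c(-c3c(OCc4ccccc4)cc(OCc4ccccc4)c4c(=O)cc(-c5ccc(OCc6ccccc6)cc5)oc34)c(OCc3ccccc3)c21 | intermediate (not isolated)
22 | (2S)-5,7-bis(benzyloxy)-2-[4-(benzyloxy)phenyl]-6-[5,7-bis(benzyloxy)-2-(4-benzyloxyphenyl)-4-oxochromen-8-yl]chroman-4-one | O=C1C[C@@H](c2ccc(OCc3ccccc3)cc2)Oc2cc(OCc3ccccc3)c(-c3c(OCc4ccccc4)cc(OCc4ccccc4)c4c(=O)cc(-c5ccc(OCc6ccccc6)cc5)oc34)c(OCc3ccccc3)c21 | intermediate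
23 | (2S)-5,7-dihydroxy-2-(4-hydroxyphenyl)-6-[5,7-dihydroxy-2-(4-hydroxyphenyl)-4-oxochromen-8-yl]chroman-4-one | O=C1C[C@@H](c2ccc(O)cc2)Oc2cc(O)c(-c3c(O)cc(O)c4c(=O)cc(-c5ccc(O)cc5)oc34)c(O)c21 | target

**Step count**

Total: 13 steps. Longest linear sequence: 12 steps (steps 2 to 13, from 1 through 3, 4, 7, 8, 13, 14, 15, 17, 18, 20 and 22 to 23).

**Steps most likely to fail**

Step 6. Oxidative addition and CO insertion at the doubly ortho-substituted, electron-rich iodide may be slow, so that aminocarbonylation by Et2NH or non-carbonylative coupling takes over. The fallback sets out from 8 and builds ring C of the flavone unit by the diketone route. Stille coupling of 8 with tributyl(1-ethoxyvinyl)stannane (PdCl2(PPh3)2, toluene, 100 °C) would give 2-[2,6-bis(benzyloxy)-4-(triisopropylsilyloxy)phenyl]-3,5-bis(benzyloxy)-6-(1-ethoxyvinyl)phenol F1, and 1 M HCl in THF would hydrolyse it to 1-{4,6-bis(benzyloxy)-3-[2,6-bis(benzyloxy)-4-(triisopropylsilyloxy)phenyl]-2-hydroxyphenyl}ethanone F2. C-aroylation of its dianion (LiN(SiMe3)2, THF, −78 °C, then 4-(benzyloxy)benzoyl chloride) would give 1-{4,6-bis(benzyloxy)-3-[2,6-bis(benzyloxy)-4-(triisopropylsilyloxy)phenyl]-2-hydroxyphenyl}-3-[4-(benzyloxy)phenyl]propane-1,3-dione F3. Cyclodehydration (TsOH, toluene, 80 °C) would close the pyranone and return to the route at 13.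

Step 4. After the first coupling the palladium may stay on the ring and insert into the second C–I bond (double arylation), and transmetalation onto the tetra-ortho-substituted axis may be slow. The fallback sets out from 3 and replaces statistical control by halogen differentiation. NBS (1 equiv, MeCN) would give 3,5-bis(benzyloxy)-2-bromophenyl acetate F4, and NIS/CF3CO2H would then give 3,5-bis(benzyloxy)-2-bromo-6-iodophenyl acetate F5. Negishi coupling with arylzinc 6 at a 1:1 ratio should take place at the C–I bond only and give 3,5-bis(benzyloxy)-2-[2,6-bis(benzyloxy)-4-(triisopropylsilyloxy)phenyl]-6-bromophenyl acetate F6. Copper-catalysed aromatic Finkelstein exchange (CuI, NaI, trans-N,N'-dimethylcyclohexane-1,2-diamine, dioxane, 110 °C) would turn the bromide into the iodide and return to the route at 7.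

Step 12. Enantiocontrol may be lost because the very nucleophilic 2-hydroxy-6-benzyloxyaroyl system closes without the catalyst (possibly already during step 11), or because the ring reopens under acid during decarboxylation. The fallback sets out from 17 and sets C2 by asymmetric conjugate addition. Me2NCH(OMe)2 (toluene, 90 °C) would give 8-{2,6-bis(benzyloxy)-3-[(E)-3-(dimethylamino)prop-2-enoyl]-4-hydroxyphenyl}-5,7-bis(benzyloxy)-2-[4-(benzyloxy)phenyl]chromen-4-one F7. Aqueous HCl in CH2Cl2 would close it to 5,7-bis(benzyloxy)-2-[4-(benzyloxy)phenyl]-8-[5,7-bis(benzyloxy)-4-oxochromen-6-yl]chromen-4-one F8. 1,4-Addition of 4-(benzyloxy)phenylboronic acid (Pd(OCOCF3)2, the t-BuPyOX enantiomer that delivers the aryl group to the face giving 2S, NH4PF6, ClCH2CH2Cl/H2O, 60 °C) would give the flavanone directly and return to the route at 22.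

**Further compounds**

F1 | step 6 | 2-[2,6-bis(benzyloxy)-4-(triisopropylsilyloxy)phenyl]-3,5-bis(benzyloxy)-6-(1-ethoxyvinyl)phenol | C=C(OCC)c1c(O)c(-c2c(OCc3ccccc3)cc(O[Si](C(C)C)(C(C)C)C(C)C)cc2OCc2ccccc2)c(OCc2ccccc2)cc1OCc1ccccc1
F2 | step 6 | 1-{4,6-bis(benzyloxy)-3-[2,6-bis(benzyloxy)-4-(triisopropylsilyloxy)phenyl]-2-hydroxyphenyl}ethanone | CC(=O)c1c(O)c(-c2c(OCc3ccccc3)cc(O[Si](C(C)C)(C(C)C)C(C)C)cc2OCc2ccccc2)c(OCc2ccccc2)cc1OCc1ccccc1
F3 | step 6 | 1-{4,6-bis(benzyloxy)-3-[2,6-bis(benzyloxy)-4-(triisopropylsilyloxy)phenyl]-2-hydroxyphenyl}-3-[4-(benzyloxy)phenyl]propane-1,3-dione | O=C(CC(=O)c1ccc(OCc2ccccc2)cc1)c1c(O)c(-c2c(OCc3ccccc3)cc(O[Si](C(C)C)(C(C)C)C(C)C)cc2OCc2ccccc2)c(OCc2ccccc2)cc1OCc1ccccc1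
F4 | step 4 | 3,5-bis(benzyloxy)-2-bromophenyl acetate | CC(=O)Oc1cc(OCc2ccccc2)cc(OCc2ccccc2)c1Br
F5 | step 4 | 3,5-bis(benzyloxy)-2-bromo-6-iodophenyl acetate | CC(=O)Oc1c(I)c(OCc2ccccc2)cc(OCc2ccccc2)c1Br
F6 | step 4 | 3,5-bis(benzyloxy)-2-[2,6-bis(benzyloxy)-4-(triisopropylsilyloxy)phenyl]-6-bromophenyl acetate | CC(=O)Oc1c(Br)c(OCc2ccccc2)cc(OCc2ccccc2)c1-c1c(OCc2ccccc2)cc(O[Si](C(C)C)(C(C)C)C(C)C)cc1OCc1ccccc1
F7 | step 12 | 8-{2,6-bis(benzyloxy)-3-[(E)-3-(dimethylamino)prop-2-enoyl]-4-hydroxyphenyl}-5,7-bis(benzyloxy)-2-[4-(benzyloxy)phenyl]chromen-4-one | CN(C)/C=C/C(=O)c1c(O)cc(OCc2ccccc2)c(-c2c(OCc3ccccc3)cc(OCc3ccccc3)c3c(=O)cc(-c4ccc(OCc5ccccc5)cc4)oc23)c1OCc1ccccc1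
F8 | step 12 | 5,7-bis(benzyloxy)-2-[4-(benzyloxy)phenyl]-8-[5,7-bis(benzyloxy)-4-oxochromen-6-yl]chromen-4-one | O=c1ccoc2cc(OCc3ccccc3)c(-c3c(OCc4ccccc4)cc(OCc4ccccc4)c4c(=O)cc(-c5ccc(OCc6ccccc6)cc5)oc34)c(OCc3ccccc3)c12
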